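**Retrosynthetic overview** (side chain numbered C1'–C12' from the ring)
1. The target is read as a C5-farnesylated, dearomatized 6-hydroxy-8-alkoxy-3,5,7-trimethylisocoumarin. The last step only frees the C8 enol from a methyl ether.
2. Key disconnection: the bonds C5'H2–C6'H= and C1'–C5 are cut together. This gives (E)-1-iodo-2,6-dimethylhepta-1,5-diene (C9), 3-methylpenta-1,4-diene (C1'–C5' plus the C3' methyl) and the flat, achiral phenol 6-hydroxy-8-methoxy-3,5,7-trimethylisocoumarin.
3. Enabling feature: ring atom C5 is ortho to O6 of the former benzenoid ring (C4a–C5–C6–C7–C8–C8a). It carries an allyl unit C1'H2–C2'H=C3'(CH3) that is separated from the C6'=C7' alkene by exactly C4'H2–C5'H2. That pattern is what alkenyl-Pd insertion into a skipped diene, a one-carbon Pd shift and C-allylation of a phenolate leave behind. The fused 2-pyrone (C1, O2, C3, C4, C4a, C8a) stays intact only if C5 is the carbon attacked.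
4. Ring order: the benzenoid ring is bought (methyl 2,4-dihydroxy-3,6-dimethylbenzoate). The pyranone ring is closed second by lateral lithiation/acylation and enol lactonization. The carbocycle is dearomatized last, in the key step, and no further ring is formed.
5. The alkenyl iodide comes from 5-bromo-2-methylpent-2-ene by acetylide alkylation and Zr-catalysed carboalumination/iodination.

Key step: step 9

Assumption: the sense of induction of the DACH-naphthyl diphosphine on this phenolate cannot be read from a close analogue, so the (R,R) ligand is written for the (5S) product and its equally available mirror image is to be used if the opposite sense is found.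

**Route**

Step 1
Reactants: 1 5-bromo-2-methylpent-2-ene
Product: 2 6-methylhept-5-en-1-yne
Conditions: LiC≡CH·H2NCH2CH2NH2 (1.3 equiv), DMSO, 10 °C to rt
Reagents that add atoms: lithium acetylide ethylenediamine complex, [Li]C#C.NCCN
Why: SN2 alkylation of an acetylide, in which the primary homoallylic bromide is displaced by lithium acetylide in DMSO and the trisubstituted alkene is a spectator.

Step 2
Reactants: 2 6-methylhept-5-en-1-yne
Product: 4 (E)-1-iodo-2,6-dimethylhepta-1,5-diene, via alkenyldimethylalane 3 (not isolated)
Conditions: Me3Al (2 equiv), Cp2ZrCl2 (0.25 equiv), CH2Cl2, 0 °C to rt; then I2, THF, −30 to 0 °C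
Reagents that add atoms: trimethylaluminium, C[Al](C)C; iodine, II
Why: Negishi carboalumination adds CH3 and Al syn across the terminal alkyne with Al at the terminal carbon, and iodinolysis of the C–Al bond goes with retention, so the E-trisubstituted alkene (later C6'=C7') is fixed here while the existing trisubstituted alkene is too hindered to carbometalate.

Step 3
Reactants: 5 methyl 2,4-dihydroxy-3,6-dimethylbenzoate
Product: 6 methyl 5-formyl-2,4-dihydroxy-3,6-dimethylbenzoate (benzoate numbering of 5 kept)
Conditions: Cl2CHOMe (1.5 equiv), TiCl4 (3 equiv), CH2Cl2, 0 °C to rt; then 1 M HCl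
Reagents that add atoms: dichloromethyl methyl ether, COC(Cl)Cl; water, O
Why: Rieche formylation, a Friedel-Crafts reaction of the titanium phenolate, can only strike C5, the one free ring position, which is ortho to the 4-OH and para to the 2-OH.

Step 4
Reactants: 6 methyl 5-formyl-2,4-dihydroxy-3,6-dimethylbenzoate
Product: 7 methyl 2,4-dihydroxy-3,5,6-trimethylbenzoate
Conditions: Et3SiH (3 equiv), CF3CO2H/CH2Cl2 1:1, rt
Reagents that add atoms: none
Why: Ionic hydrogenation, in which the protonated aldehyde and then the benzylic cation stabilized by the ortho and para oxygen atoms each take a hydride from the silane, so that ArCHO should go to ArCH3 without touching the ester.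

Step 5
Reactants: 7 methyl 2,4-dihydroxy-3,5,6-trimethylbenzoate
Product: 8 methyl 2-hydroxy-4-(methoxymethoxy)-3,5,6-trimethylbenzoate
Conditions: MOMCl (1.2 equiv), i-Pr2NEt (1.5 equiv), CH2Cl2, 0 °C to rt
Reagents that add atoms: chloromethyl methyl ether, COCCl
Why: Chemoselective Williamson-type O-alkylation, because the 2-OH is tied up in a hydrogen bond to the ester carbonyl and is much less nucleophilic, so the small electrophile should react at the 4-OH only.

Step 6
Reactants: 8 methyl 2-hydroxy-4-(methoxymethoxy)-3,5,6-trimethylbenzoate
Product: 9 methyl 2-methoxy-4-(methoxymethoxy)-3,5,6-trimethylbenzoate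
Conditions: MeI (3 equiv), K2CO3 (3 equiv), DMF, 50 °C
Reagents that add atoms: iodomethane, CI
Why: Williamson etherification methylates the remaining chelated phenol, and this methyl ether later serves as the O8 blocking group of the key step.

Step 7
Reactants: 9 methyl 2-methoxy-4-(methoxymethoxy)-3,5,6-trimethylbenzoate
Product: 12 methyl 2-methoxy-4-(methoxymethoxy)-3,5-dimethyl-6-(2-oxopropyl)benzoate, via benzylic lithium species 10 (not isolated), via chelated tetrahedral adduct 11 (not isolated)
Conditions: LDA (1.3 equiv), THF, −78 °C; MeC(O)N(OMe)Me (1.5 equiv), −78 to 0 °C; sat. aq NH4Cl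
Reagents that add atoms: N-methoxy-N-methylacetamide, CC(=O)N(C)OC
Why: Lateral lithiation of an o-toluate followed by a Weinreb ketone synthesis, in which only the C6 methyl group is conjugated with the ester and is deprotonated by LDA, the two ortho substituents shield the ester from self-condensation, and the chelated adduct 11 prevents over-addition.

Step 8
Reactants: 12 methyl 2-methoxy-4-(methoxymethoxy)-3,5-dimethyl-6-(2-oxopropyl)benzoate
Product: 13 6-hydroxy-8-methoxy-3,5,7-trimethyl-1H-isochromen-1-one
Conditions: CF3CO2H/H2O 19:1, 60 °C
Reagents that add atoms: none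
Why: Acid-catalysed acetal hydrolysis frees O6 and acid-catalysed enol lactonization (6-exo-trig attack of the ketone enol oxygen on the protonated ester, loss of methanol) closes the pyranone ring, while an aryl methyl ether is stable to trifluoroacetic acid.

Step 9
Reactants: 4 (E)-1-iodo-2,6-dimethylhepta-1,5-diene; 13 6-hydroxy-8-methoxy-3,5,7-trimethyl-1H-isochromen-1-one; 14 3-methylpenta-1,4-diene
Product: 17 (5S)-8-methoxy-3,5,7-trimethyl-5-[(2E,6E)-3,7,11-trimethyldodeca-2,6,10-trien-1-yl]-1H-isochromene-1,6(5H)-dione, via caesium phenolate 15 (not isolated), via farnesylpalladium iodide 16 (not isolated)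
Conditions: Pd2(dba)3·CHCl3 (2.5 mol %), (R,R)-DACH-naphthyl diphosphine (7 mol %), Cs2CO3 (1.5 equiv), 13 (1.2 equiv), 14 (3 equiv), degassed 1,4-dioxane, 50 °C, sealed tube
Reagents that add atoms: none
Why: Proposed new method: Pd(0) inserts into the C–I bond of 4 with retention of the E geometry, the alkenyl-Pd species adds syn across one vinyl group of 14 with carbon going to the terminal CH2 (this makes the bond between the alkenyl CH C6' and the CH2 group C5'), β-hydride elimination of the tertiary allylic C3'–H and re-insertion then move palladium by one carbon to the 1,1-disubstituted π-allyl complex 16, and its unsubstituted terminus C1' is attacked outer-sphere by ring carbon C5 of phenolate 15, which turns the benzenoid ring into the cyclohexadienone. The closest known reaction types are the three-component coupling of aryl or vinylic halides, non-conjugated dienes and soft carbon nucleophiles by palladium migration (Heck/Tsuji-Trost relay) and the Pd/DACH-diphosphine intermolecular asymmetric allylic dearomatization of 1,3-dialkyl-2-naphthols, of which 13 is a hetero-analogue, and what is new is their merger with a phenolate carbon as the terminating nucleophile. No ring is closed, and the step makes two C–C bonds, one E-trisubstituted alkene and the quaternary stereocentre from three achiral components. C5 is the only new stereocentre and is controlled by the C2-symmetric ligand, whose chiral pocket should let the flat phenolate meet the CH2 terminus with one face only, while the new C2'=C3' alkene should be E because the four-coordinate Pd–H/η2-diene complex has no site for η4 binding, re-inserts from the s-trans diene and so places the long chain syn on the allyl unit. Site selectivity on the nucleophile is secured by the O8 methyl ether (it crowds C7, removes the second enolizable oxygen and leaves a neutral product that cannot be allylated again), by the fact that attack at C5 keeps the C4a=C8a bond inside an intact 2-pyrone just as attack at C1 of a 2-naphthol keeps the benzo ring, and by the reversibility of O6-allylation under Pd(0). The direction of palladium migration is the open point: a shift towards the old alkenyl group gives a π-allyl with only secondary and tertiary termini, which the hindered C5 nucleophile should not attack and which can revert through the Pd–H/diene stage, so the primary terminus of 16 should drain the equilibrium, and the remote C10'=C11' alkene cannot interfere because it lies trans to palladium across C6'=C7'.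

Step 10
Reactants: 17 (5S)-8-methoxy-3,5,7-trimethyl-5-[(2E,6E)-3,7,11-trimethyldodeca-2,6,10-trien-1-yl]-1H-isochromene-1,6(5H)-dione
Product: 19 (5S)-8-hydroxy-3,5,7-trimethyl-5-[(2E,6E)-3,7,11-trimethyldodeca-2,6,10-trien-1-yl]-1H-isochromene-1,6(5H)-dione, via lithium enolate 18 (not isolated)
Conditions: LiI (5 equiv), EtOAc, 70 °C, slow N2 stream; then cold 1 M HCl
Reagents that add atoms: none
Why: SN2 O-demethylation by iodide, the reaction type used with lithium halides for methyl esters and for enol methyl ethers of cyclic β-diketones, should work because the leaving group is a vinylogous carboxylate held by lithium between O8 and the lactone carbonyl, no acid strong enough to start polyene cyclization is present, and the quaternary C5 has no pathway for epimerization.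

**Compound list**
1 | 5-bromo-2-methylpent-2-ene | CC(C)=CCCBr | starting material
2 | 6-methylhept-5-en-1-yne | CC(C)=CCCC#C | intermediate
3 | (E)-(2,6-dimethylhepta-1,5-dien-1-yl)dimethylalane | CC(C)=CCC/C(C)=C/[Al](C)C | intermediate
4 | (E)-1-iodo-2,6-dimethylhepta-1,5-diene | CC(C)=CCC/C(C)=C/I | intermediate
5 | methyl 2,4-dihydroxy-3,6-dimethylbenzoate | COC(=O)c1c(C)cc(O)c(C)c1O | starting material
6 | methyl 5-formyl-2,4-dihydroxy-3,6-dimethylbenzoate | COC(=O)c1c(C)c(C=O)c(O)c(C)c1O | intermediate
7 | methyl 2,4-dihydroxy-3,5,6-trimethylbenzoate | COC(=O)c1c(C)c(C)c(O)c(C)c1O | intermediate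
8 | methyl 2-hydroxy-4-(methoxymethoxy)-3,5,6-trimethylbenzoate | COC(=O)c1c(C)c(C)c(OCOC)c(C)c1O | intermediate
9 | methyl 2-methoxy-4-(methoxymethoxy)-3,5,6-trimethylbenzoate | COC(=O)c1c(C)c(C)c(OCOC)c(C)c1OC | intermediate
10 | methyl 6-(lithiomethyl)-2-methoxy-4-(methoxymethoxy)-3,5-dimethylbenzoate | COC(=O)c1c(C[Li])c(C)c(OCOC)c(C)c1OC | intermediate
11 | lithium alkoxide adduct of 10 to N-methoxy-N-methylacetamide (racemic at the carbinol carbon) | COC(=O)c1c(CC(C)(O[Li])N(C)OC)c(C)c(OCOC)c(C)c1OC | intermediate
12 | methyl 2-methoxy-4-(methoxymethoxy)-3,5-dimethyl-6-(2-oxopropyl)benzoate | COC(=O)c1c(CC(C)=O)c(C)c(OCOC)c(C)c1OC | intermediate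
13 | 6-hydroxy-8-methoxy-3,5,7-trimethyl-1H-isochromen-1-one | Cc1cc2c(C)c(O)c(C)c(OC)c2c(=O)o1 | intermediate
14 | 3-methylpenta-1,4-diene | C=CC(C)C=C | starting material
15 | caesium 8-methoxy-3,5,7-trimethyl-1-oxo-1H-isochromen-6-olate | Cc1cc2c(C)c([O-])c(C)c(OC)c2c(=O)o1.[Cs+] | intermediate
16 | (2E,6E)-farnesylpalladium(II) iodide, π-allyl complex drawn in its η1 form, diphosphine omitted | CC(C)=CCC/C(C)=C/CC/C(C)=C/C[Pd]I | intermediate
17 | (5S)-8-methoxy-3,5,7-trimethyl-5-[(2E,6E)-3,7,11-trimethyldodeca-2,6,10-trien-1-yl]-1H-isochromene-1,6(5H)-dione | CC(C)=CCC/C(C)=C/CC/C(C)=C/C[C@]1(C)C(=O)C(C)=C(OC)c2c1cc(C)oc2=O | intermediate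
18 | lithium enolate (O8) of 19 | CC(C)=CCC/C(C)=C/CC/C(C)=C/C[C@]1(C)C(=O)C(C)=C(O[Li])c2c1cc(C)oc2=O | intermediate
19 | (5S)-8-hydroxy-3,5,7-trimethyl-5-[(2E,6E)-3,7,11-trimethyldodeca-2,6,10-trien-1-yl]-1H-isochromene-1,6(5H)-dione | CC(C)=CCC/C(C)=C/CC/C(C)=C/C[C@]1(C)C(=O)C(C)=C(O)c2c1cc(C)oc2=O | target

**Step count**
Total step count: 10. Longest linear sequence: 8 steps (steps 3 to 10, from 5). Steps 1 and 2 form the short branch that joins in step 9.

**Steps most likely to fail**

1. Step 9.
 - What may go wrong:
 - Palladium may migrate towards the alkenyl side instead of towards the second vinyl group.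
 - The Pd–H stage may be intercepted by base, so that the sequence ends as a plain Heck reaction.
 - Pd–H may isomerize the skipped diene into conjugation.
 - Face selection on the phenolate, or syn/anti selection on the allyl unit, may be weak.
 - Allylation may take place at O6 or C7.
 - Fallback: it uses known reaction types only, forms the same alkenyl–CH2 bond, sets out from 13 and 4 and comes back at 17.
 - Methyl vinyl ketone and vinylmagnesium bromide give 3-methylpenta-1,4-dien-3-ol F1.
 - n-BuLi and then ClCO2Me turn this alcohol into methyl 3-methylpenta-1,4-dien-3-yl carbonate F2.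
 - Pd2(dba)3/(R,R)-DACH-naphthyl diphosphine-catalysed asymmetric allylic dearomatization of 13 with F2 follows. It runs by ionization, loss of CO2 and attack of C5 on the CH2 terminus of the vinyl-substituted π-allyl, in dioxane at rt. It should give (5S)-8-methoxy-3,5,7-trimethyl-5-[(2E)-3-methylpenta-2,4-dien-1-yl]-1H-isochromene-1,6(5H)-dione F3.
 - 9-BBN in THF should add to the terminal vinyl group only, to give the homoallylic B-alkyl-9-borabicyclo[3.3.1]nonane F4.
 - A B-alkyl Suzuki-Miyaura coupling of F4 with 4 [PdCl2(dppf), AsPh3, Cs2CO3, DMF/H2O, rt] gives 17.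

2. Step 10.
 - What may go wrong:
 - Attack of iodide on the methyl group may be too slow below the temperature at which sigmatropic shifts of the allyl dienone or attack on the pyrone begin.
 - Iodomethane that is not swept out may re-alkylate the enolate.
 - Fallback: it sets out from 17 and comes back at 18.
 - Vinylogous saponification with LiOH in THF/H2O at 0 °C to rt breaks the other bond of the ether. Hydroxide adds to ring carbon C8 and methoxide is expelled (addition–elimination), as practised on enol methyl ethers of prenylated cyclic β-diketones.
 - Any pyrone ring opened on the way should re-close on the acidic work-up of step 10.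
 - No compound outside the list is made (F0).

3. Step 8.
 - What may go wrong:
 - The doubly ortho-substituted ester may resist attack by the enol.
 - Forcing the acid conditions may cause loss of the O8 methyl group.
 - Fallback: it sets out from 12 and comes back at 13, and it activates the carboxyl group instead of the ester.
 - SN2 cleavage of the hindered methyl ester (LiI, pyridine, reflux) gives 2-methoxy-4-(methoxymethoxy)-3,5-dimethyl-6-(2-oxopropyl)benzoic acid F5.
 - Trifluoroacetic anhydride (CH2Cl2, 0 °C) forms the mixed anhydride, which the enol captures, to give 8-methoxy-6-(methoxymethoxy)-3,5,7-trimethyl-1H-isochromen-1-one F6.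
 - HCl in MeOH (40 °C) removes the acetal to give 13.

**Further compounds**
F1 | step 9 | 3-methylpenta-1,4-dien-3-ol | C=CC(C)(O)C=C
F2 | step 9 | methyl 3-methylpenta-1,4-dien-3-yl carbonate | C=CC(C)(C=C)OC(=O)OC
F3 | step 9 | (5S)-8-methoxy-3,5,7-trimethyl-5-[(2E)-3-methylpenta-2,4-dien-1-yl]-1H-isochromene-1,6(5H)-dione | C=C/C(C)=C/C[C@]1(C)C(=O)C(C)=C(OC)c2c1cc(C)oc2=O
F4 | step 9 | (5S)-5-[(2E)-5-(9-borabicyclo[3.3.1]nonan-9-yl)-3-methylpent-2-en-1-yl]-8-methoxy-3,5,7-trimethyl-1H-isochromene-1,6(5H)-dione | C1CCC2CCCC1B2CC/C(C)=C/C[C@]3(C)C(=O)C(C)=C(OC)c4c3cc(C)oc4=O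
F0 | step 10 | none | none
F5 | step 8 | 2-methoxy-4-(methoxymethoxy)-3,5-dimethyl-6-(2-oxopropyl)benzoic acid | OC(=O)c1c(CC(C)=O)c(C)c(OCOC)c(C)c1OC
F6 | step 8 | 8-methoxy-6-(methoxymethoxy)-3,5,7-trimethyl-1H-isochromen-1-one | Cc1cc2c(C)c(OCOC)c(C)c(OC)c2c(=O)o1
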